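**Plan**

- Labdane numbering is used: ring A is C1, C2, C3, C4, C5, C10 and ring B is C5 to C10. On C4 the equatorial methyl is C18 and the axial CH2OH is C19; C20 is the methyl on C10; the side chain C11 to C16 sits on C9.
- Retrosynthesis: after the silyl group on O19 is added back, one step cuts C4–C5, C1–C2 and C9–C10. This leaves (2E,6E)-farnesyl acetate (C5 to C17 plus C1 and C20) and a five-carbon Z enal (C2, C3, C4, C18, C19).
- Enabling feature: C1 and C20 are the two methyl groups of the terminal C5=C10 isopropylidene of farnesyl acetate. C5 can therefore bond to C4 in an ene reaction that turns C1 into the CH2 end of an isopropenyl group, which then attacks the C2 formyl carbon.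
- Forward: 4-methylfuran-2(5H)-one is opened to the Z enal (steps 1 to 3). Step 4 joins it to farnesyl acetate and closes ring A, then ring B, in the same flask. Step 5 frees O19.
- Stereochemistry: C4 and C5 come from a chiral oxazaborolidinium catalyst together with the Z geometry of the enal; C2, C10 and C9 come from two chair closures; the 13E alkene and the acetate arrive with farnesyl acetate.

Key step: step 4

Assumption: the catalyst of step 4 is taken as whichever enantiomer leaves the Re face of C4 of aldehyde 4 open.

**Step 1**
Reactants: 1 4-methylfuran-2(5H)-one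
Product: 2 (2Z)-4-hydroxy-N-methoxy-N,3-dimethylbut-2-enamide
Conditions: MeNH(OMe)·HCl, Me3Al, CH2Cl2, 0 °C to rt; aq. Rochelle salt; crude product used at once
Reagents that add atoms: N,O-dimethylhydroxylamine hydrochloride, CNOC.Cl
Why: Aminolysis of the lactone by the aluminum amide formed in the flask (Weinreb amide formation) cleaves only the acyl C–O bond, so the Z geometry of the ring passes unchanged to the open chain and no stereocenter is formed.

**Step 2**
Reactants: 2 (2Z)-4-hydroxy-N-methoxy-N,3-dimethylbut-2-enamide
Product: 3 (2Z)-4-{[tert-butyl(diphenyl)silyl]oxy}-N-methoxy-N,3-dimethylbut-2-enamide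
Conditions: TBDPSCl, imidazole, DMF, 0 °C to rt
Reagents that add atoms: tert-butyl(chloro)diphenylsilane (TBDPSCl), CC(C)(C)[Si](Cl)(c1ccccc1)c1ccccc1
Why: Silylation of the primary allylic alcohol (silyl ether formation) removes the hydroxyl that could re-close the lactone and installs a bulky group that tolerates Lewis acid and is a poor neighbouring nucleophile.

**Step 3**
Reactants: 3 (2Z)-4-{[tert-butyl(diphenyl)silyl]oxy}-N-methoxy-N,3-dimethylbut-2-enamide
Product: 4 (2Z)-4-{[tert-butyl(diphenyl)silyl]oxy}-3-methylbut-2-enal
Conditions: i-Bu2AlH, THF, −78 °C; aq. Rochelle salt, 0 °C; used within hours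
Reagents that add atoms: none
Why: Reduction of the N-methoxy-N-methyl amide by i-Bu2AlH at −78 °C stops at the aldehyde level (Weinreb amide reduction), and the cold, neutral work-up should leave the Z alkene and the silyl ether as they are.

**Step 4**
Reactants: 4 (2Z)-4-{[tert-butyl(diphenyl)silyl]oxy}-3-methylbut-2-enal; 5 (2E,6E)-farnesyl acetate
Product: 7 (2R,4S,5R,9S,10R,13E)-19-{[tert-butyl(diphenyl)silyl]oxy}-2-hydroxylabda-7,13-dien-15-yl acetate, via ene-adduct aldehyde 6 (not isolated)
Conditions: 5 (2 equiv), N-protonated 3,3-diphenyl-1-(o-tolyl)tetrahydro-1H,3H-pyrrolo[1,2-c][1,3,2]oxazaborole bis(trifluoromethanesulfonyl)imide (20 mol%, from the oxazaborole and HNTf2; enantiomer chosen for the configuration of 7), CH2Cl2, −78 to −40 °C; aq. NaHCO3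
Reagents that add atoms: none
Why: Proposed new method: the boron Lewis acid binds the formyl oxygen of 4, C5 of the terminal C5=C10 isopropylidene of 5 attacks C4 while a hydrogen of the C1 methyl passes to C3 (conjugate ene reaction) to give aldehyde 6, whose C2 formyl group is then activated by the same acid and attacked by C1 of the new C10=C1 isopropenyl group (Prins closure), after which the tertiary C10 cation is taken by C9 of the C8=C9 alkene and the C8 cation loses the axial H7. The closest known reactions are the Me2AlCl-promoted ene reaction and ene/carbonyl-ene cyclohexanol annulation of α,β-unsaturated aldehydes with alkenes, the enantioselective activation of enals by oxazaborolidinium ions in cycloadditions, and aldehyde- or acetal-initiated cation–olefin cyclization; new are the β,β-disubstituted enal as ene acceptor, the asymmetric version and the joining of the three events. Ring A (C1, C2, C3, C4, C5, C10) closes 6-endo at the C10=C1 alkene through a chair with the C6 chain, the C18 methyl and the boron-bound O2 equatorial, and ring B (C5 to C10) closes 6-endo at the C8=C9 alkene through a second chair. C4 is set by the catalyst, which should leave only the Re face of C4 open, and by the Z geometry of 4, which keeps C19 on the formyl side where the C10 end of the alkene also lies, so that C19 becomes axial; C5 is set in the same event because the hydrogen comes from the methyl group syn to H5 and the C6 chain points away from the enal; C2 takes the equatorial oxygen since an axial one would meet the axial C19 group; C10 is attacked by C9 anti to that axial group, which gives the trans ring fusion with axial C20; C9 follows from the E geometry of the C8=C9 alkene. The step needs attack at the terminal and not the internal alkene of 5, which the lower hindrance of the isopropylidene group and the use of 5 in excess should favor, and it needs the cascade to stop after ring B, which the poorly nucleophilic C13=C14 alkene next to the acetate secures.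

**Step 5**
Reactants: 7 (2R,4S,5R,9S,10R,13E)-19-{[tert-butyl(diphenyl)silyl]oxy}-2-hydroxylabda-7,13-dien-15-yl acetate
Product: 8 (2R,4S,5R,9S,10R,13E)-2,19-dihydroxylabda-7,13-dien-15-yl acetate (CNP0165423.1)
Conditions: HF·pyridine, pyridine, THF, 0 °C to rt
Reagents that add atoms: none
Why: Buffered acidic fluoride cleaves the Si–O bond (silyl ether deprotection) while the acetate, the secondary hydroxyl and both trisubstituted alkenes should be inert, so no stereocenter is touched.

**Compound list**

1 | 4-methylfuran-2(5H)-one | CC1=CC(=O)OC1 | starting material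
2 | (2Z)-4-hydroxy-N-methoxy-N,3-dimethylbut-2-enamide | CON(C)C(=O)/C=C(/C)CO | intermediate
3 | (2Z)-4-{[tert-butyl(diphenyl)silyl]oxy}-N-methoxy-N,3-dimethylbut-2-enamide | CON(C)C(=O)/C=C(/C)CO[Si](c1ccccc1)(c1ccccc1)C(C)(C)C | intermediate
4 | (2Z)-4-{[tert-butyl(diphenyl)silyl]oxy}-3-methylbut-2-enal | O=C/C=C(/C)CO[Si](c1ccccc1)(c1ccccc1)C(C)(C)C | intermediate
5 | (2E,6E)-farnesyl acetate, (2E,6E)-3,7,11-trimethyldodeca-2,6,10-trien-1-yl acetate | CC(=O)OC/C=C(\C)CC/C=C(\C)CCC=C(C)C | starting material
6 | (2E,6E,10R,11S)-11-({[tert-butyl(diphenyl)silyl]oxy}methyl)-3,7,11-trimethyl-13-oxo-10-(prop-1-en-2-yl)trideca-2,6-dien-1-yl acetate (open-chain ene adduct; C4 and C5 of the target already set) | CC(=O)OC/C=C(\C)CC/C=C(\C)CC[C@H](C(C)=C)[C@@](C)(CO[Si](c1ccccc1)(c1ccccc1)C(C)(C)C)CC=O | intermediate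
7 | (2R,4S,5R,9S,10R,13E)-19-{[tert-butyl(diphenyl)silyl]oxy}-2-hydroxylabda-7,13-dien-15-yl acetate (trans-decalin; 2-OH equatorial, C19 axial on C4, 5α-H, 9α-H, 10β-methyl) | CC(=O)OC/C=C(\C)CC[C@H]1C(C)=CC[C@H]2[C@@](C)(CO[Si](c3ccccc3)(c3ccccc3)C(C)(C)C)C[C@H](O)C[C@]12C | intermediate
8 | (2R,4S,5R,9S,10R,13E)-2,19-dihydroxylabda-7,13-dien-15-yl acetate (15-acetoxylabda-7,13E-diene-2α,19-diol) | CC(=O)OC/C=C(\C)CC[C@H]1C(C)=CC[C@H]2[C@@](C)(CO)C[C@H](O)C[C@]12C | target

Total step count: 5.
Longest linear sequence: 5 steps (1 → 2 → 3 → 4 → 7 → 8); 5 is bought.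

**Steps most likely to fail**

1. Step 4 (proposed new method). What may go wrong:
   - poor facial or exo selectivity in the bond formation between C4 and C5;
   - attack of the internal alkene of 5, or of the formyl carbon instead of C4;
   - Z to E isomerization of the enal before it reacts, which would invert C4;
   - proton loss toward the exocyclic C8=C17 position at the end.

   Fallback (sets out from 4 and 5, returns to the route at 7): the events are run apart with achiral Lewis acids of the known kind and the enantiomers are parted at the end. Me2AlCl (1.1 equiv, CH2Cl2, −78 to −20 °C) effects the ene reaction and gives aldehyde 6 as the racemate, that is together with the mirror-image aldehyde F1; the pair is purified by chromatography. SnCl4 (2 equiv, CH2Cl2, −78 °C) then brings about the aldehyde-initiated closure of rings A and B and gives 7 together with the mirror-image bicycle F2. Chromatography on a chiral stationary phase (supercritical CO2/MeOH) removes F2 and returns 7.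

2. Step 3. What may go wrong: Z to E isomerization of the enal, or partial conjugate reduction, during the amide reduction and the purification. Fallback (sets out from 3, returns at 4): the cold reduction mixture is worked up and the crude aldehyde is reduced at once with NaBH4/CeCl3·7H2O (MeOH, −40 °C) to the Z allylic alcohol F3. F3 is stable and can be freed from any E isomer by chromatography. Immediately before step 4 it is oxidized under neutral conditions (Dess–Martin periodinane, NaHCO3, CH2Cl2, 0 °C) and 4 is used without purification.

3. Step 5. What may go wrong: incomplete cleavage of the hindered axial neopentyl silyl ether, or loss or migration of the acetate if the fluoride conditions are forced. Fallback (sets out from 7, returns at 8): both groups are removed on purpose and the acetate is put back selectively. K2CO3 in MeOH gives the diol silyl ether F4; Bu4NF (THF, 50 °C) gives the triol F5. Candida antarctica lipase B with vinyl acetate (tert-butyl methyl ether, rt) should then acetylate only the unhindered primary allylic hydroxyl at C15 and give 8.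

**Further compounds**

F1 | step 4 | (2E,6E,10S,11R)-11-({[tert-butyl(diphenyl)silyl]oxy}methyl)-3,7,11-trimethyl-13-oxo-10-(prop-1-en-2-yl)trideca-2,6-dien-1-yl acetate (mirror image of 6) | CC(=O)OC/C=C(\C)CC/C=C(\C)CC[C@@H](C(C)=C)[C@](C)(CO[Si](c1ccccc1)(c1ccccc1)C(C)(C)C)CC=O
F2 | step 4 | (2S,4R,5S,9R,10S,13E)-19-{[tert-butyl(diphenyl)silyl]oxy}-2-hydroxylabda-7,13-dien-15-yl acetate (mirror image of 7) | CC(=O)OC/C=C(\C)CC[C@@H]1C(C)=CC[C@@H]2[C@](C)(CO[Si](c3ccccc3)(c3ccccc3)C(C)(C)C)C[C@@H](O)C[C@@]12C
F3 | step 3 | (2Z)-4-{[tert-butyl(diphenyl)silyl]oxy}-3-methylbut-2-en-1-ol | OC/C=C(/C)CO[Si](c1ccccc1)(c1ccccc1)C(C)(C)C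
F4 | step 5 | (2R,4S,5R,9S,10R,13E)-19-{[tert-butyl(diphenyl)silyl]oxy}labda-7,13-diene-2,15-diol | OC/C=C(\C)CC[C@H]1C(C)=CC[C@H]2[C@@](C)(CO[Si](c3ccccc3)(c3ccccc3)C(C)(C)C)C[C@H](O)C[C@]12C
F5 | step 5 | (2R,4S,5R,9S,10R,13E)-labda-7,13-diene-2,15,19-triol | OC/C=C(\C)CC[C@H]1C(C)=CC[C@H]2[C@@](C)(CO)C[C@H](O)C[C@]12C
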